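**Strategy.** The plan rests on cutting the bond between arene carbon C1 of ring A and the tertiary carbinol carbon, with ring A carried as a cyclohexenone until after this bond exists. The 1,2,4-pattern of ring A (C1 carbinol, C2 OMe, C4 Me) is already written into 3-methylcyclohex-2-enone (C6, C1 and C3 respectively). A kinetic alpha-prime aldol addition to acetonide-protected dihydroxyacetone therefore installs the whole glycerol side chain, correctly placed, in one operation. The precursors are the two commercial ketones themselves. Aromatisation, O-methylation, acetal removal and acylation of the two primary hydroxyls then finish the target.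

Key step: step 1

Remark: the target has no stereocentre, because the carbinol carbon bears two identical acyloxymethyl arms. The single racemic centre of aldol 5 (C6) becomes an arene carbon in step 2, so no stereocontrol is planned. The structures of both aldol partners and of the aldol product were checked against the target and needed no correction.

**Step 1**
Reactants: 1 3-methylcyclohex-2-en-1-one; 2 2,2-dimethyl-1,3-dioxan-5-one
Product: 5 rac-6-(5-hydroxy-2,2-dimethyl-1,3-dioxan-5-yl)-3-methylcyclohex-2-en-1-one, via lithium dienolate 3 (not isolated), via lithium aldolate 4 (not isolated)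
Conditions: LiN(i-Pr)2 (1.05 equiv), THF, −78 °C, slow addition of 1; then 2 (1.2 equiv, freshly distilled, hydrate-free), −78 °C; AcOH in THF at −78 °C, then warm
Reagents that add atoms: none
Why: Directed (kinetic) aldol addition: the hindered amide base removes a C6 hydrogen of 1 irreversibly at −78 °C, giving the cross-conjugated lithium dienolate 3 rather than the extended dienolate that equilibration through C4 or the C3 methyl would produce. Dienolate 3 attacks the carbonyl carbon of 2 through C6 in a closed, lithium-bridged six-membered transition state to give the chelated lithium aldolate 4, forming the single new C–C bond between the future arene C1 and the carbinol carbon; no ring is closed. The closest known reaction type is the alpha-prime aldol addition of kinetically generated cyclohexenone lithium enolates to ketones. The only new stereocentre (C6) arises racemic and needs no control, because it becomes an sp2 arene carbon in step 2, and the carbinol carbon is not stereogenic since the two arms of its dioxane ring are identical. The selectivities required are alpha-prime over gamma deprotonation, secured by slow addition of 1 to a slight excess of base at −78 °C, and carbonyl addition over proton transfer from the enolisable ketone, favoured by the inductive activation of the carbonyl of 2 by its two beta oxygen atoms. Protonation of 4 with acetic acid at −78 °C before warming should prevent retro-aldol reversal.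

**Step 2**
Reactants: 5 rac-6-(5-hydroxy-2,2-dimethyl-1,3-dioxan-5-yl)-3-methylcyclohex-2-en-1-one
Product: 7 5-(2-hydroxy-4-methylphenyl)-2,2-dimethyl-1,3-dioxan-5-ol, via dienone tautomer 6 (not isolated)
Conditions: Pd(O2CCF3)2 (5 mol%), 2-(dimethylamino)pyridine (10 mol%), TsOH (10 mol%), O2 (1 atm), DMSO, 80 °C
Reagents that add atoms: none
Why: Palladium-catalysed aerobic dehydrogenation of a cyclohexenone to a phenol: a divalent palladium enolate formed at C6 should undergo beta-hydride elimination from C5 to give dienone 6, which tautomerises irreversibly to phenol 7 while O2 reoxidises zerovalent palladium, and the sulfonic acid is kept equimolar with the aminopyridine so that no free strong acid meets the acetonide or the beta-hydroxy ketone.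

**Step 3**
Reactants: 7 5-(2-hydroxy-4-methylphenyl)-2,2-dimethyl-1,3-dioxan-5-ol; 8 methyl iodide
Product: 10 5-(2-methoxy-4-methylphenyl)-2,2-dimethyl-1,3-dioxan-5-ol, via potassium phenoxide 9 (not isolated)
Conditions: MeI (1.5 equiv), K2CO3 (2 equiv), DMF, room temperature
Reagents that add atoms: methyl iodide (compound 8), CI
Why: Williamson ether synthesis: carbonate deprotonates only the phenol, which is far more acidic than the tertiary alcohol, and phenoxide 9 is methylated by SN2 attack on methyl iodide while the acetonide is inert to base.

**Step 4**
Reactants: 10 5-(2-methoxy-4-methylphenyl)-2,2-dimethyl-1,3-dioxan-5-ol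
Product: 11 2-(2-methoxy-4-methylphenyl)propane-1,2,3-triol
Conditions: AcOH/H2O (4:1), 40 °C; evaporation with toluene
Reagents that add atoms: none
Why: Acid-catalysed acetal hydrolysis: warm aqueous acetic acid should cleave the isopropylidene ketal of the 1,3-diol yet is too weak to ionise the tertiary benzylic alcohol, whose cation is further disfavoured by the two flanking oxygenated carbons.

**Step 5**
Reactants: 11 2-(2-methoxy-4-methylphenyl)propane-1,2,3-triol; 12 isobutyryl chloride
Product: 14 2-hydroxy-2-(2-methoxy-4-methylphenyl)propane-1,3-diyl bis(2-methylpropanoate), via monoisobutyrate 13 (not isolated)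
Conditions: isobutyryl chloride (2.3 equiv), pyridine, CH2Cl2, 0 °C to room temperature
Reagents that add atoms: isobutyryl chloride (compound 12), CC(C)C(=O)Cl
Why: Chemoselective O-acylation (nucleophilic acyl substitution): the two primary hydroxyls should react with the acid chloride in pyridine through monoester 13, whereas the hindered tertiary benzylic hydroxyl is not acylated in the absence of an acyl-transfer catalyst.

**Compound list**
1 | 3-methylcyclohex-2-en-1-one | CC1=CC(=O)CCC1 | starting material
2 | 2,2-dimethyl-1,3-dioxan-5-one | CC1(C)OCC(=O)CO1 | starting material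
3 | lithium 5-methylcyclohexa-1,5-dien-1-olate (cross-conjugated dienolate of 1) | [Li+].[O-]C1=CCCC(C)=C1 | intermediate
4 | lithium 2,2-dimethyl-5-(4-methyl-2-oxocyclohex-3-en-1-yl)-1,3-dioxan-5-olate (racemic) | [Li+].CC1=CC(=O)C(CC1)C1([O-])COC(C)(C)OC1 | intermediate
5 | rac-6-(5-hydroxy-2,2-dimethyl-1,3-dioxan-5-yl)-3-methylcyclohex-2-en-1-one | CC1=CC(=O)C(CC1)C1(O)COC(C)(C)OC1 | intermediate
6 | 6-(5-hydroxy-2,2-dimethyl-1,3-dioxan-5-yl)-3-methylcyclohexa-2,5-dien-1-one | CC1=CC(=O)C(=CC1)C1(O)COC(C)(C)OC1 | intermediate
7 | 5-(2-hydroxy-4-methylphenyl)-2,2-dimethyl-1,3-dioxan-5-ol | Cc1ccc(c(O)c1)C1(O)COC(C)(C)OC1 | intermediate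
8 | methyl iodide | CI | starting material
9 | potassium 2-(5-hydroxy-2,2-dimethyl-1,3-dioxan-5-yl)-5-methylphenolate | [K+].Cc1ccc(c([O-])c1)C1(O)COC(C)(C)OC1 | intermediate
10 | 5-(2-methoxy-4-methylphenyl)-2,2-dimethyl-1,3-dioxan-5-ol | COc1cc(C)ccc1C1(O)COC(C)(C)OC1 | intermediate
11 | 2-(2-methoxy-4-methylphenyl)propane-1,2,3-triol | COc1cc(C)ccc1C(O)(CO)CO | intermediate
12 | isobutyryl chloride (2-methylpropanoyl chloride) | CC(C)C(=O)Cl | starting material
13 | rac-2,3-dihydroxy-2-(2-methoxy-4-methylphenyl)propyl 2-methylpropanoate | COc1cc(C)ccc1C(O)(CO)COC(=O)C(C)C | intermediate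
14 | 2-hydroxy-2-(2-methoxy-4-methylphenyl)propane-1,3-diyl bis(2-methylpropanoate) | COc1cc(C)ccc1C(O)(COC(=O)C(C)C)COC(=O)C(C)C | target

**Total step count:** 5
**Longest linear sequence:** 5 steps (1 → 5 → 7 → 10 → 11 → 14)

**Steps most likely to fail**

Step 1. The dienolate may be quenched by proton transfer from the acidic alpha-methylene groups of ketone 2, it may equilibrate to the extended dienolate, or the aldolate may revert by retro-aldol cleavage during quench and warming. The fallback sets out from compound 2 and comes back to the route at compound 10, so steps 2 and 3 are then not needed. It brings the arene in ready-made instead of building it from the enone. Commercial 1-bromo-2-methoxy-4-methylbenzene F1 would undergo bromine–lithium exchange (n-BuLi, THF, −78 °C) to give (2-methoxy-4-methylphenyl)lithium F2. Addition of this aryllithium to ketone 2 at −78 °C should give lithium 5-(2-methoxy-4-methylphenyl)-2,2-dimethyl-1,3-dioxan-5-olate F3, and aqueous NH4Cl quench then delivers compound 10.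

Step 2. Palladation at the hindered, fully substituted C6 position may be slow. Heat- and acid-promoted retro-aldol fragmentation, dehydration of the beta-hydroxy ketone, or migration and loss of the acetal could then overtake aromatisation. The fallback sets out from compound 5 and comes back at compound 7, and it moves the oxidation to a silyl dienol ether at room temperature (Saegusa–Ito oxidation). Me3SiOSO2CF3 and Et3N in CH2Cl2 at 0 °C should cap the tertiary hydroxyl, which blocks retro-aldol cleavage, and convert the enone into its silyl dienol ether. The product is 2-[2,2-dimethyl-5-(trimethylsilyloxy)-1,3-dioxan-5-yl]-5-methyl-1-(trimethylsilyloxy)cyclohexa-1,5-diene F4; a regioisomeric dienol ether would converge on the same arene. Pd(OAc)2 (1 equiv) in MeCN at room temperature should then give, after beta-hydride elimination and tautomerisation, 2-[2,2-dimethyl-5-(trimethylsilyloxy)-1,3-dioxan-5-yl]-5-methylphenol F5. K2CO3 in MeOH removes the remaining silyl ether to return compound 7.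

Step 5. Acylation may stall at the monoester because the second hydroxyl is neopentyl-like, and forcing conditions could then acylate the tertiary hydroxyl. The fallback sets out from compound 11 and comes back at compound 14, replacing chemical acylation by biocatalytic transesterification. Immobilised Candida antarctica lipase B with excess ethenyl 2-methylpropanoate F6 in tert-butyl methyl ether at 40 °C should acylate only the primary hydroxyls, passing through monoester 13. A lipase does not accept a tertiary alcohol, and release of acetaldehyde makes each acyl transfer irreversible.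

**Further compounds**
F1 | step 1 | 1-bromo-2-methoxy-4-methylbenzene | COc1cc(C)ccc1Br
F2 | step 1 | (2-methoxy-4-methylphenyl)lithium | [Li]c1ccc(C)cc1OC
F3 | step 1 | lithium 5-(2-methoxy-4-methylphenyl)-2,2-dimethyl-1,3-dioxan-5-olate | [Li+].COc1cc(C)ccc1C1([O-])COC(C)(C)OC1
F4 | step 2 | 2-[2,2-dimethyl-5-(trimethylsilyloxy)-1,3-dioxan-5-yl]-5-methyl-1-(trimethylsilyloxy)cyclohexa-1,5-diene | C[Si](C)(C)OC1=C(CCC(C)=C1)C1(O[Si](C)(C)C)COC(C)(C)OC1
F5 | step 2 | 2-[2,2-dimethyl-5-(trimethylsilyloxy)-1,3-dioxan-5-yl]-5-methylphenol | Cc1ccc(c(O)c1)C1(O[Si](C)(C)C)COC(C)(C)OC1
F6 | step 5 | ethenyl 2-methylpropanoate | CC(C)C(=O)OC=C
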